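The route disconnects the cyclohexane ring at the C2–C3 bond (ring CH2 to CHBr). A cation–olefin cyclisation lets an (E)-bromoalkene attack a primary triflate at C2, and chloride then opens the resulting bromonium ion at C4. In one operation this closes the ring and sets C3 and C4. It exploits the fact that bromine at C3, chlorine at C4 and the C1 side chain are all equatorial, the trans-diequatorial arrangement that bromochlorination of a cyclohexene would not favour. The precursor is acyclic: a triflate whose C1 and C7 centres come from a butyrolactone template, with the acetyl group masked as an ethynyl group and the side-chain bromohydrin already in place.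

Key step: step 13

Remark on the chemistry (numbering used throughout): ring C1 bears the side chain, C2 is the ring CH2 next to it, C3 is CHBr, C4 is C(CH3)Cl, then C5 and C6. In the side chain C7 is the carbinol carbon, C8 the CH2, C9 the CHBr and C10 the C(CH3)2OH carbon. C9 is introduced as an (S)-epoxide and inverted by bromide.

Step 1
Reactants: 1 hex-5-yn-1-ol
Product: 3 (E)-6-bromo-5-methylhex-5-en-1-ol, via alkenylalane 2 (not isolated)
Conditions: AlMe3, Cp2ZrCl2 (cat.), CH2Cl2, 0 °C to rt; then NBS, THF, −30 to 0 °C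
Reagents that add atoms: trimethylaluminium C[Al](C)C; N-bromosuccinimide O=C1CCC(=O)N1Br
Why: Zirconium-catalysed Negishi carboalumination adds methyl and aluminium syn across the terminal alkyne with aluminium at the terminus, and bromodealumination with retention leaves bromine cis to the methyl group and trans to the chain (E).

Step 2
Reactants: 3 (E)-6-bromo-5-methylhex-5-en-1-ol
Product: 4 (E)-6-bromo-5-methylhex-5-enoic acid
Conditions: TEMPO (cat.), PhI(OAc)2, MeCN/H2O, rt
Reagents that add atoms: water O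
Why: TEMPO/PhI(OAc)2 oxidation in wet acetonitrile takes a primary alcohol through the aldehyde hydrate to the carboxylic acid and should not touch the electron-poor bromoalkene.

Step 3
Reactants: 4 (E)-6-bromo-5-methylhex-5-enoic acid; 5 (S)-4-benzyl-1,3-oxazolidin-2-one
Product: 7 (S)-4-benzyl-3-[(E)-6-bromo-5-methylhex-5-enoyl]-1,3-oxazolidin-2-one, via mixed pivalic anhydride 6 (not isolated)
Conditions: PivCl, Et3N, THF, −20 °C; then 5, LiCl, rt
Reagents that add atoms: none
Why: N-Acylation of the oxazolidinone through the mixed pivalic anhydride with LiCl/Et3N activation is the standard mild entry to the substrate for an auxiliary-controlled alkylation.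

Step 4
Reactants: 7 (S)-4-benzyl-3-[(E)-6-bromo-5-methylhex-5-enoyl]-1,3-oxazolidin-2-one; 8 tert-butyl bromoacetate
Product: 10 tert-butyl (3R,6E)-3-{[(4S)-4-benzyl-2-oxo-1,3-oxazolidin-3-yl]carbonyl}-7-bromo-6-methylhept-6-enoate, via sodium enolate 9 (not isolated)
Conditions: NaN(SiMe3)2, THF, −78 °C; then 8, −78 to −40 °C
Reagents that add atoms: none
Why: Evans asymmetric alkylation, in which the chelated (Z)-enolate is alkylated by the reactive α-bromo ester on the face opposite the benzyl group, sets the future ring carbon C1.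

Step 5
Reactants: 10 tert-butyl (3R,6E)-3-{[(4S)-4-benzyl-2-oxo-1,3-oxazolidin-3-yl]carbonyl}-7-bromo-6-methylhept-6-enoate
Product: 12 (4R)-4-[(3E)-4-bromo-3-methylbut-3-en-1-yl]oxolan-2-one, via hydroxy ester 11 (not isolated)
Conditions: LiBH4, THF, H2O (1 equiv), 0 °C; then p-TsOH·H2O (cat.), toluene, 50 °C
Reagents that add atoms: none
Why: LiBH4 reduces the exocyclic imide carbonyl chemoselectively to the primary alcohol with release of the auxiliary, and acid-catalysed transesterification of the γ-hydroxy tert-butyl ester closes the butyrolactone.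

Step 6
Reactants: 12 (4R)-4-[(3E)-4-bromo-3-methylbut-3-en-1-yl]oxolan-2-one; 13 1-bromo-3-methylbut-2-ene (prenyl bromide)
Product: 15 (3R,4R)-4-[(3E)-4-bromo-3-methylbut-3-en-1-yl]-3-(3-methylbut-2-en-1-yl)oxolan-2-one, via lithium enolate 14 (not isolated)
Conditions: LiN(i-Pr)2, THF, −78 °C; then 13, DMPU, −78 to −30 °C
Reagents that add atoms: none
Why: Enolate alkylation of a β-substituted butyrolactone with an allylic bromide takes place anti to the β-substituent (trans product), and this centre is re-enolised in the next step.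

Step 7
Reactants: 15 (3R,4R)-4-[(3E)-4-bromo-3-methylbut-3-en-1-yl]-3-(3-methylbut-2-en-1-yl)oxolan-2-one
Product: 17 (3R,4S)-4-[(3E)-4-bromo-3-methylbut-3-en-1-yl]-3-hydroxy-3-(3-methylbut-2-en-1-yl)oxolan-2-one, via potassium enolate 16 (not isolated)
Conditions: KN(SiMe3)2, THF, −78 °C; then 2-(phenylsulfonyl)-3-phenyloxaziridine, −78 °C
Reagents that add atoms: 2-(phenylsulfonyl)-3-phenyloxaziridine O=S(=O)(c1ccccc1)N1OC1c1ccccc1
Why: Davis hydroxylation of the tetrasubstituted enolate should again occur anti to the β-substituent, placing the hydroxyl trans and the prenyl group cis to it, which sets C7 relative to C1.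

Step 8
Reactants: 17 (3R,4S)-4-[(3E)-4-bromo-3-methylbut-3-en-1-yl]-3-hydroxy-3-(3-methylbut-2-en-1-yl)oxolan-2-one
Product: 18 (3R,4S)-4-[(3E)-4-bromo-3-methylbut-3-en-1-yl]-3-(3-methylbut-2-en-1-yl)-3-(triethylsilyloxy)oxolan-2-one
Conditions: Et3SiOTf, 2,6-lutidine, CH2Cl2, −78 to 0 °C
Reagents that add atoms: triethylsilyl triflate CC[Si](CC)(CC)OS(=O)(=O)C(F)(F)F
Why: Silylation of the hindered tertiary alcohol with a silyl triflate is reliable and keeps this oxygen from participating or fragmenting in the later ionisation step.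

Step 9
Reactants: 18 (3R,4S)-4-[(3E)-4-bromo-3-methylbut-3-en-1-yl]-3-(3-methylbut-2-en-1-yl)-3-(triethylsilyloxy)oxolan-2-one
Product: 19 (3R,4S)-4-[(3E)-4-bromo-3-methylbut-3-en-1-yl]-3-(3-methylbut-2-en-1-yl)-3-(triethylsilyloxy)oxolan-2-ol (lactol, both anomers)
Conditions: i-Bu2AlH, CH2Cl2, −78 °C
Reagents that add atoms: none
Why: Partial reduction of a lactone with i-Bu2AlH at low temperature stops at the aluminium hemiacetal and gives the lactol.

Step 10
Reactants: 19 (3R,4S)-4-[(3E)-4-bromo-3-methylbut-3-en-1-yl]-3-(3-methylbut-2-en-1-yl)-3-(triethylsilyloxy)oxolan-2-ol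
Product: 20 (2S,3R)-2-[(3E)-4-bromo-3-methylbut-3-en-1-yl]-3-ethynyl-6-methyl-3-(triethylsilyloxy)hept-5-en-1-ol
Conditions: dimethyl (1-diazo-2-oxopropyl)phosphonate, K2CO3, MeOH, 0 °C to rt
Reagents that add atoms: dimethyl (1-diazo-2-oxopropyl)phosphonate CC(=O)C(=[N+]=[N-])P(=O)(OC)OC
Why: Ohira–Bestmann homologation of the open hydroxy-aldehyde form of the lactol gives the terminal alkyne, a masked acetyl group, and frees the primary C2 hydroxyl.

Step 11
Reactants: 20 (2S,3R)-2-[(3E)-4-bromo-3-methylbut-3-en-1-yl]-3-ethynyl-6-methyl-3-(triethylsilyloxy)hept-5-en-1-ol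
Product: 21 (2S,3R)-2-[(3E)-4-bromo-3-methylbut-3-en-1-yl]-3-{[(2S)-3,3-dimethyloxiran-2-yl]methyl}-3-(triethylsilyloxy)pent-4-yn-1-ol
Conditions: ent-Shi ketone (enantiomer of the D-fructose-derived ketone, cat.), KHSO5 (Oxone), K2CO3, Bu4NHSO4, MeCN/CH2(OMe)2/aq. Na2B4O7 buffer, 0 °C
Reagents that add atoms: potassium peroxymonosulfate [K+].[O-]S(=O)(=O)OO
Why: Shi asymmetric epoxidation oxidises the electron-rich trisubstituted prenyl alkene in preference to the bromoalkene and the alkyne, and by the spiro transition-state model this ketone enantiomer is expected to give the (S)-epoxide.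

Step 12
Reactants: 21 (2S,3R)-2-[(3E)-4-bromo-3-methylbut-3-en-1-yl]-3-{[(2S)-3,3-dimethyloxiran-2-yl]methyl}-3-(triethylsilyloxy)pent-4-yn-1-ol
Product: 22 (2S,3R,5R)-5-bromo-2-[(3E)-4-bromo-3-methylbut-3-en-1-yl]-3-ethynyl-6-methyl-3-(triethylsilyloxy)heptane-1,6-diol
Conditions: Li2NiBr4 (stock solution), THF, 0 °C to rt
Reagents that add atoms: dilithium tetrabromonickelate [Li+].[Li+].[Ni+2].[Br-].[Br-].[Br-].[Br-]
Why: Opening of the trisubstituted epoxide by soft bromide is an SN2 reaction at the less substituted carbon, so C9 is inverted to the (R)-bromide and the tertiary alcohol is released.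

Step 13
Reactants: 22 (2S,3R,5R)-5-bromo-2-[(3E)-4-bromo-3-methylbut-3-en-1-yl]-3-ethynyl-6-methyl-3-(triethylsilyloxy)heptane-1,6-diol
Product: 24 (3R,5R)-3-bromo-5-[(1S,3S,4S)-3-bromo-4-chloro-4-methylcyclohexyl]-2-methyl-5-(triethylsilyloxy)hept-6-yn-2-ol, via primary triflate 23 (not isolated)
Conditions: Tf2O, 2,6-di-tert-butyl-4-methylpyridine, CH2Cl2, −78 °C; then Et4N[ZnCl3] (pre-formed from Et4NCl and ZnCl2), (CF3)2CHOH, −40 to 0 °C
Reagents that add atoms: tetraethylammonium trichlorozincate CC[N+](CC)(CC)CC.Cl[Zn-](Cl)Cl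
Why: Proposed new method: ionisation of the primary triflate in strongly ionising, non-nucleophilic (CF3)2CHOH is expected to be assisted by the pendant (E)-bromoalkene, whose bromine-bearing carbon C3 attacks C2 from the rear while the charge developing at tertiary C4 is bridged by bromine; the closest known reaction type is the solvolytic π-cyclisation of hex-5-enyl sulfonates, combined with the reversible chloride capture of β-bromo carbocations in the same solvent. The six-membered ring closes 6-endo-trig with respect to the alkene (exo-tet at C2) through a chair in which the bulky C1 substituent is equatorial. Because the alkene is E, bromine at C3 is placed equatorial and cis to the C1 substituent, so C3 is controlled by alkene geometry and the existing C1 centre. Chloride then opens the bromonium ion at tertiary C4 anti to bromine, which sets C4 and gives the trans-diequatorial bromochloride. The step needs carbon–carbon bond formation at C2 to outrun direct chloride displacement of the triflate; this is addressed by offering chloride only as the weakly nucleophilic chlorozincate in a hydrogen-bonding solvent and by the β-branching at C2, and no oxygen nucleophile in the substrate can reach C2 through a five- or six-membered ring.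

Step 14
Reactants: 24 (3R,5R)-3-bromo-5-[(1S,3S,4S)-3-bromo-4-chloro-4-methylcyclohexyl]-2-methyl-5-(triethylsilyloxy)hept-6-yn-2-ol
Product: 25 (3R,5R)-3-bromo-5-[(1S,3S,4S)-3-bromo-4-chloro-4-methylcyclohexyl]-2-methylhept-6-yne-2,5-diol
Conditions: HF·pyridine, THF/pyridine, 0 °C to rt
Reagents that add atoms: none
Why: Fluoride-mediated cleavage of the silyl ether under buffered acidic conditions spares the bromohydrin, which base would close to an epoxide.

Step 15
Reactants: 25 (3R,5R)-3-bromo-5-[(1S,3S,4S)-3-bromo-4-chloro-4-methylcyclohexyl]-2-methylhept-6-yne-2,5-diol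
Product: 26 (3R,5R)-5-bromo-3-[(1S,3S,4S)-3-bromo-4-chloro-4-methylcyclohexyl]-3,6-dihydroxy-6-methylheptan-2-one (target)
Conditions: Ph3PAuNTf2 (cat.), H2O, 1,4-dioxane, 40 °C
Reagents that add atoms: water O
Why: Gold-catalysed Markovnikov hydration of the terminal alkyne of a tertiary propargylic alcohol gives the α-hydroxy methyl ketone under neutral, silver-free conditions that should leave the alkyl halides untouched.

Compound list
1 | hex-5-yn-1-ol | C#CCCCCO | starting material
2 | dimethyl{(E)-6-[(dimethylalumanyl)oxy]-2-methylhex-1-en-1-yl}alane | C[Al](C)/C=C(\C)CCCCO[Al](C)C | intermediate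
3 | (E)-6-bromo-5-methylhex-5-en-1-ol | OCCCC/C(C)=C/Br | intermediate
4 | (E)-6-bromo-5-methylhex-5-enoic acid | OC(=O)CCC/C(C)=C/Br | intermediate
5 | (S)-4-benzyl-1,3-oxazolidin-2-one | O=C1N[C@@H](Cc2ccccc2)CO1 | starting material
6 | (E)-6-bromo-5-methylhex-5-enoic pivalic anhydride | CC(C)(C)C(=O)OC(=O)CCC/C(C)=C/Br | intermediate
7 | (S)-4-benzyl-3-[(E)-6-bromo-5-methylhex-5-enoyl]-1,3-oxazolidin-2-one | O=C(CCC/C(C)=C/Br)N1[C@@H](Cc2ccccc2)COC1=O | intermediate
8 | tert-butyl bromoacetate | CC(C)(C)OC(=O)CBr | starting material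
9 | sodium (Z)-enolate of 7 | [Na+].[O-]/C(=C\CC/C(C)=C/Br)N1[C@@H](Cc2ccccc2)COC1=O | intermediate
10 | tert-butyl (3R,6E)-3-{[(4S)-4-benzyl-2-oxo-1,3-oxazolidin-3-yl]carbonyl}-7-bromo-6-methylhept-6-enoate | CC(C)(C)OC(=O)C[C@H](C(=O)N1[C@@H](Cc2ccccc2)COC1=O)CC/C(C)=C/Br | intermediate
11 | tert-butyl (3R,6E)-7-bromo-3-(hydroxymethyl)-6-methylhept-6-enoate | CC(C)(C)OC(=O)C[C@H](CO)CC/C(C)=C/Br | intermediate
12 | (4R)-4-[(3E)-4-bromo-3-methylbut-3-en-1-yl]oxolan-2-one | O=C1C[C@H](CO1)CC/C(C)=C/Br | intermediate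
13 | 1-bromo-3-methylbut-2-ene (prenyl bromide) | CC(C)=CCBr | starting material
14 | lithium enolate of 12 | [Li+].[O-]C1=C[C@H](CO1)CC/C(C)=C/Br | intermediate
15 | (3R,4R)-4-[(3E)-4-bromo-3-methylbut-3-en-1-yl]-3-(3-methylbut-2-en-1-yl)oxolan-2-one | O=C1[C@H](CC=C(C)C)[C@H](CO1)CC/C(C)=C/Br | intermediate
16 | potassium enolate of 15 | [K+].[O-]C1=C(CC=C(C)C)[C@H](CO1)CC/C(C)=C/Br | intermediate
17 | (3R,4S)-4-[(3E)-4-bromo-3-methylbut-3-en-1-yl]-3-hydroxy-3-(3-methylbut-2-en-1-yl)oxolan-2-one | O=C1[C@@](O)(CC=C(C)C)[C@H](CO1)CC/C(C)=C/Br | intermediate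
18 | (3R,4S)-4-[(3E)-4-bromo-3-methylbut-3-en-1-yl]-3-(3-methylbut-2-en-1-yl)-3-(triethylsilyloxy)oxolan-2-one | O=C1[C@@](O[Si](CC)(CC)CC)(CC=C(C)C)[C@H](CO1)CC/C(C)=C/Br | intermediate
19 | (3R,4S)-4-[(3E)-4-bromo-3-methylbut-3-en-1-yl]-3-(3-methylbut-2-en-1-yl)-3-(triethylsilyloxy)oxolan-2-ol, both anomers | OC1[C@@](O[Si](CC)(CC)CC)(CC=C(C)C)[C@H](CO1)CC/C(C)=C/Br | intermediate
20 | (2S,3R)-2-[(3E)-4-bromo-3-methylbut-3-en-1-yl]-3-ethynyl-6-methyl-3-(triethylsilyloxy)hept-5-en-1-ol | C#C[C@@](O[Si](CC)(CC)CC)(CC=C(C)C)[C@H](CO)CC/C(C)=C/Br | intermediate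
21 | (2S,3R)-2-[(3E)-4-bromo-3-methylbut-3-en-1-yl]-3-{[(2S)-3,3-dimethyloxiran-2-yl]methyl}-3-(triethylsilyloxy)pent-4-yn-1-ol | C#C[C@@](O[Si](CC)(CC)CC)(C[C@@H]1OC1(C)C)[C@H](CO)CC/C(C)=C/Br | intermediate
22 | (2S,3R,5R)-5-bromo-2-[(3E)-4-bromo-3-methylbut-3-en-1-yl]-3-ethynyl-6-methyl-3-(triethylsilyloxy)heptane-1,6-diol | C#C[C@@](O[Si](CC)(CC)CC)(C[C@@H](Br)C(C)(C)O)[C@H](CO)CC/C(C)=C/Br | intermediate
23 | (2S,3R,5R)-5-bromo-2-[(3E)-4-bromo-3-methylbut-3-en-1-yl]-3-ethynyl-6-hydroxy-6-methyl-3-(triethylsilyloxy)heptyl trifluoromethanesulfonate | C#C[C@@](O[Si](CC)(CC)CC)(C[C@@H](Br)C(C)(C)O)[C@H](COS(=O)(=O)C(F)(F)F)CC/C(C)=C/Br | intermediate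
24 | (3R,5R)-3-bromo-5-[(1S,3S,4S)-3-bromo-4-chloro-4-methylcyclohexyl]-2-methyl-5-(triethylsilyloxy)hept-6-yn-2-ol | C#C[C@@](O[Si](CC)(CC)CC)(C[C@@H](Br)C(C)(C)O)[C@H]1CC[C@](C)(Cl)[C@@H](Br)C1 | intermediate
25 | (3R,5R)-3-bromo-5-[(1S,3S,4S)-3-bromo-4-chloro-4-methylcyclohexyl]-2-methylhept-6-yne-2,5-diol | C#C[C@@](O)(C[C@@H](Br)C(C)(C)O)[C@H]1CC[C@](C)(Cl)[C@@H](Br)C1 | intermediate
26 | (3R,5R)-5-bromo-3-[(1S,3S,4S)-3-bromo-4-chloro-4-methylcyclohexyl]-3,6-dihydroxy-6-methylheptan-2-one | CC(=O)[C@@](O)(C[C@@H](Br)C(C)(C)O)[C@H]1CC[C@](C)(Cl)[C@@H](Br)C1 | target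

Total step count: 15
Longest linear sequence: 15 steps (from 1 to 26)

Steps most likely to fail

Step 13 (proposed new method). Direct displacement of the triflate by chloride, participation of the side-chain bromine at C2, or proton loss from the cyclised cation could outrun the intended π-cyclisation and chloride capture.

Step 12. Bromide could open the epoxide at the tertiary carbon, or the free primary hydroxyl could open it intramolecularly to a cyclic ether, so the regiochemistry of ring opening may be lost. The fallback sets out from 20 and forms the bromohydrin by bromonium formation and water capture (NBS, THF/H2O, 0 °C), where Markovnikov regiochemistry (bromine secondary, hydroxyl tertiary) is inherent. Facial selectivity is not controlled, so 22 would have to be separated from its C5 epimer, the (2S,3R,5S)-bromohydrin F1. The fallback returns at 22.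

Step 10. Under K2CO3/MeOH the triethylsilyl group may migrate from the tertiary oxygen to the anomeric or primary oxygen, or be lost, and homologation of the hindered lactol may be slow. The fallback changes the protecting-group order and sets out from 17. Reduction with i-Bu2AlH should give the unprotected lactol (3R,4S)-4-[(3E)-4-bromo-3-methylbut-3-en-1-yl]-3-(3-methylbut-2-en-1-yl)oxolane-2,3-diol F2. Ohira–Bestmann homologation should give (2S,3R)-2-[(3E)-4-bromo-3-methylbut-3-en-1-yl]-3-ethynyl-6-methylhept-5-ene-1,3-diol F3. Double silylation (Et3SiOTf, 2,6-lutidine) should give the bis(triethylsilyl) ether of that diol, F4, and selective methanolysis of the primary silyl ether (PPTS, MeOH, 0 °C) returns to the route at 20.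

Further compounds
F1 | step 12 | (2S,3R,5S)-5-bromo-2-[(3E)-4-bromo-3-methylbut-3-en-1-yl]-3-ethynyl-6-methyl-3-(triethylsilyloxy)heptane-1,6-diol | C#C[C@@](O[Si](CC)(CC)CC)(C[C@H](Br)C(C)(C)O)[C@H](CO)CC/C(C)=C/Br
F2 | step 10 | (3R,4S)-4-[(3E)-4-bromo-3-methylbut-3-en-1-yl]-3-(3-methylbut-2-en-1-yl)oxolane-2,3-diol, both anomers | OC1[C@@](O)(CC=C(C)C)[C@H](CO1)CC/C(C)=C/Br
F3 | step 10 | (2S,3R)-2-[(3E)-4-bromo-3-methylbut-3-en-1-yl]-3-ethynyl-6-methylhept-5-ene-1,3-diol | C#C[C@@](O)(CC=C(C)C)[C@H](CO)CC/C(C)=C/Br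
F4 | step 10 | bis(triethylsilyl) ether of F3 (both hydroxyls silylated) | C#C[C@@](O[Si](CC)(CC)CC)(CC=C(C)C)[C@H](CO[Si](CC)(CC)CC)CC/C(C)=C/Br
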